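Within 6.0 s, does a held gas keep up with what the substrate takes from it, at each of these charges? That is the question for this row of flasks.

| flask | substrate | gas | time |
|---|---|---|---|
| zeta | 0.50 mM | 1.0 mM (held) | 6.0 s |
| theta | 1.0 mM | 1.0 mM (held) | 6.0 s |
| gamma | 2.0 mM | 1.0 mM (held) | 6.0 s |
| alpha | 4.0 mM | 1.0 mM (held) | 6.0 s |

    substrate + reagent → intermediate + by-product (k1 = 68.1 L mol⁻¹ s⁻¹)
    intermediate → product (k2 = 0.174 s⁻¹)
    gas ⇌ reagent, rate k3*(csat - [reagent]) (k3 = 5.45 s⁻¹, csat = 1.0 mM)

* amount of intermediate at the end, in percent of the substrate charged for zeta, theta, gamma, alpha, in this order
* how the row runs (falls all the way / hardly changes / rises all the way / falls, then rises / rises, then falls)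

- at the start none of reagent is dissolved
- "hardly changes" means that all values lie within two and a half points (for a concentration: within two and a half percent of the largest)
- run time (zeta): 6.0 s

The bench rule says yes: with the gas held, dissolved reagent sits at saturation, so the substrate falls pseudo-first-order with constant 0.0681 s⁻¹, and the charge cancels from the percentage of intermediate. Two consecutive first-order steps, the second at 0.174 s⁻¹, then give us 20.1% at the end. The start without reagent we set aside, because the time constant of uptake, about 0.183 s, is far shorter than the run.

The border of the rule comes from the balance of reagent. Past that start, uptake, the transfer coefficient times the gap to saturation, nearly equals use, the first step's constant times substrate times reagent. So reagent stands at saturation divided by 1 plus the draw-down, which is the first step's constant times the substrate present over the transfer coefficient; at alpha's charge, larger than the others, it is 5.00%. We put the border of the rule where the draw-down reaches 1, at a substrate of 80.0 mM, far above alpha's charge. Taking intermediate as roughly proportional to reagent, we estimate that the draw-down puts alpha about 1 percentage point under the rule's figure. We commit to a row just below 20.1% that hardly changes.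

The forecast, holding that “Dissolved reagent therefore reaches a quasi-steady value”, gave 19.8%, 19.7%, 19.6% and 19.3%, and called the shape hardly changes. It names a value for each flask, where we gave the rule's figure and a rough estimate for alpha.

The simulation gives 19.8%, 19.7%, 19.6% and 19.3%: hardly changes. In zeta, uptake of gas had 84% of its turnover behind it by 0.600 s, while the first step had 20% of its own behind it by 1.20 s. In zeta that first step was still running at the end, with 67.4% of the substrate left and the second step turning intermediate into product, 12.8% by then. Scaling the draw-down by the substrate left at 3.00 s gives 0.960 mM of reagent for alpha, and the flask held 0.960 mM. Gamma, at half alpha's charge, reckons to 0.980 mM and held 0.979 mM.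

Its constants stand for no real mixture; the run is a simulation.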